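**Retrosynthetic overview**
1. Target 32 ⇐ hydrogenolysis of four benzyl ethers ⇐ fluoride removal of four silyl ethers from 30.
2. 30 ⇐ trans-selective alkylation of the lithium enolate of (S)-lactone 29 with benzylic bromide 16 (C3–CH2 bond).
3. 29 (the only ring that is built: lactol first, then lactone) ⇐ Evans alkylation of pentenoyl imide 24 with benzylic bromide 22, reductive auxiliary removal, alkene cleavage, oxidation.
4. 16 and 22 ⇐ one N-arylacetyl oxazolidinone 10 plus O-benzylvanillin 11 by intermolecular aldol addition: boron syn aldol for the (1S,2R) side chain, MgCl2-catalysed anti aldol for the (1S,2S) side chain.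
5. 10 ⇐ methyl vanillate by O-allylation, Claisen rearrangement and alkene cleavage to the arylacetic acid.

Assumption: the SMILES is read literally, i.e. a (3S,4S)-lactone with the (1S,2S) side chain on the ring of the C4 benzyl group and the (1S,2R) side chain on the ring of the C3 benzyl group.

Abbreviations in names: ArBn = 4-(benzyloxy)-3-methoxyphenyl; TBS = tert-butyldimethylsilyl.

**Route**

Step 1
Reactants: 1 methyl vanillate (methyl 4-hydroxy-3-methoxybenzoate); 2 allyl bromide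
Product: 3 methyl 4-(allyloxy)-3-methoxybenzoate
Conditions: K2CO3, acetone, reflux
Reagents that add atoms: none
Why: Williamson ether synthesis of a phenoxide with a reactive allylic bromide.

Step 2
Reactants: 3 methyl 4-(allyloxy)-3-methoxybenzoate
Product: 4 methyl 3-allyl-4-hydroxy-5-methoxybenzoate
Conditions: neat, N2, 200 °C
Reagents that add atoms: none
Why: aromatic Claisen rearrangement, a [3,3]-sigmatropic shift to the only free ortho position followed by rearomatisation.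

Step 3
Reactants: 4 methyl 3-allyl-4-hydroxy-5-methoxybenzoate
Product: 5 methyl 3-allyl-4-(benzyloxy)-5-methoxybenzoate
Conditions: BnBr, K2CO3, DMF, 60 °C
Reagents that add atoms: benzyl bromide BrCc1ccccc1
Why: Williamson benzylation protects the phenol for all later base, hydride and enolate steps.

Step 4
Reactants: 5 methyl 3-allyl-4-(benzyloxy)-5-methoxybenzoate
Product: 6 methyl 4-(benzyloxy)-3-methoxy-5-(2-oxoethyl)benzoate
Conditions: OsO4 (2 mol%), NaIO4, 2,6-lutidine, dioxane/H2O, rt; crude product used at once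
Reagents that add atoms: sodium periodate [Na+].[O-]I(=O)(=O)=O (terminal oxidant; the carbonyl oxygen is delivered through catalytic OsO4 O=[Os](=O)(=O)=O)
Why: Lemieux–Johnson oxidation (dihydroxylation and periodate cleavage) shortens the allyl group to the arylacetaldehyde without touching the arene.

Step 5
Reactants: 6 methyl 4-(benzyloxy)-3-methoxy-5-(2-oxoethyl)benzoate
Product: 7 2-[2-(benzyloxy)-3-methoxy-5-(methoxycarbonyl)phenyl]acetic acid
Conditions: NaClO2, NaH2PO4, 2-methyl-2-butene, t-BuOH/H2O, 0 °C to rt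
Reagents that add atoms: sodium chlorite [Na+].[O-]Cl=O
Why: Pinnick oxidation converts the aldehyde to the acid under buffered conditions that leave the ester and benzyl ether alone.

Step 6
Reactants: 7 2-[2-(benzyloxy)-3-methoxy-5-(methoxycarbonyl)phenyl]acetic acid; 8 (S)-4-benzyloxazolidin-2-one
Product: 10 methyl 3-{2-[(S)-4-benzyl-2-oxooxazolidin-3-yl]-2-oxoethyl}-4-(benzyloxy)-5-methoxybenzoate, via mixed pivalic anhydride 9 (not isolated)
Conditions: t-BuCOCl, Et3N, THF, −20 °C; then LiCl, 8, −20 °C to rt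
Reagents that add atoms: pivaloyl chloride CC(C)(C)C(Cl)=O (its atoms stay only in intermediate 9)
Why: N-acylation of the oxazolidinone through the mixed anhydride, which is attacked at the unhindered arylacetyl carbonyl.

Step 7
Reactants: 10 methyl 3-{2-[(S)-4-benzyl-2-oxooxazolidin-3-yl]-2-oxoethyl}-4-(benzyloxy)-5-methoxybenzoate; 11 4-(benzyloxy)-3-methoxybenzaldehyde (O-benzylvanillin)
Product: 12 methyl 3-{(2S,3S)-1-[(S)-4-benzyl-2-oxooxazolidin-3-yl]-3-ArBn-3-hydroxy-1-oxopropan-2-yl}-4-(benzyloxy)-5-methoxybenzoate (syn adduct)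
Conditions: Bu2BOTf, i-Pr2NEt, CH2Cl2, 0 °C; then 11, −78 to 0 °C; then pH 7 buffer, MeOH, H2O2, 0 °C
Reagents that add atoms: none
Why: Evans syn aldol addition, in which the Z boron enolate reacts through a closed chair transition state with the auxiliary carbonyl turned away and so sets both new centres as (2S,3S).

Step 8
Reactants: 12 syn adduct
Product: 13 methyl 4-(benzyloxy)-3-[(1S,2R)-1-ArBn-1,3-dihydroxypropan-2-yl]-5-methoxybenzoate
Conditions: LiBH4, MeOH (1 equiv), THF, 0 °C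
Reagents that add atoms: none
Why: reductive cleavage of the activated imide carbonyl is much faster than reduction of the electron-rich aryl methyl ester at 0 °C and leaves both centres untouched (the descriptor of C2 changes from S to R only through the CIP ranking).

Step 9
Reactants: 13 methyl 4-(benzyloxy)-3-[(1S,2R)-1-ArBn-1,3-dihydroxypropan-2-yl]-5-methoxybenzoate
Product: 14 methyl 4-(benzyloxy)-3-[(1S,2R)-1-ArBn-1,3-bis(TBS-oxy)propan-2-yl]-5-methoxybenzoate
Conditions: TBSOTf, 2,6-lutidine, CH2Cl2, −78 to 0 °C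
Reagents that add atoms: tert-butyldimethylsilyl triflate CC(C)(C)[Si](C)(C)OS(=O)(=O)C(F)(F)F
Why: silyl triflate silylation caps both the primary and the hindered benzylic hydroxyl as base-stable ethers that are removed later without acid.

Step 10
Reactants: 14 methyl 4-(benzyloxy)-3-[(1S,2R)-1-ArBn-1,3-bis(TBS-oxy)propan-2-yl]-5-methoxybenzoate
Product: 15 {4-(benzyloxy)-3-[(1S,2R)-1-ArBn-1,3-bis(TBS-oxy)propan-2-yl]-5-methoxyphenyl}methanol
Conditions: i-Bu2AlH, CH2Cl2, −78 to 0 °C; aq. potassium sodium tartrate work-up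
Reagents that add atoms: none
Why: hydride reduction of the benzoate ester to the benzylic alcohol, with silyl and benzyl ethers inert.

Step 11
Reactants: 15 {4-(benzyloxy)-3-[(1S,2R)-1-ArBn-1,3-bis(TBS-oxy)propan-2-yl]-5-methoxyphenyl}methanol
Product: 16 4-(benzyloxy)-3-[(1S,2R)-1-ArBn-1,3-bis(TBS-oxy)propan-2-yl]-5-methoxybenzyl bromide
Conditions: CBr4, PPh3, CH2Cl2, 0 °C; used at once
Reagents that add atoms: carbon tetrabromide BrC(Br)(Br)Br
Why: Appel bromination converts the primary benzylic alcohol to the bromide under neutral conditions that spare the silyl ethers.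

Step 12
Reactants: 10 methyl 3-{2-[(S)-4-benzyl-2-oxooxazolidin-3-yl]-2-oxoethyl}-4-(benzyloxy)-5-methoxybenzoate; 11 4-(benzyloxy)-3-methoxybenzaldehyde
Product: 18 methyl 3-{(2R,3S)-1-[(S)-4-benzyl-2-oxooxazolidin-3-yl]-3-ArBn-3-hydroxy-1-oxopropan-2-yl}-4-(benzyloxy)-5-methoxybenzoate (anti adduct), via trimethylsilyl ether 17 (not isolated)
Conditions: MgCl2 (20 mol%), Et3N, Me3SiCl, EtOAc, rt; then AcOH/THF/H2O, rt
Reagents that add atoms: chlorotrimethylsilane C[Si](C)(C)Cl (its atoms stay only in intermediate 17)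
Why: Evans magnesium-halide-catalysed anti aldol addition, in which the chelated Z magnesium enolate adds to the non-enolisable aldehyde on the face away from the auxiliary benzyl group through a boat transition state and in situ silylation makes the addition irreversible, setting (2R,3S).

Step 13
Reactants: 18 anti adduct
Product: 19 methyl 4-(benzyloxy)-3-[(1S,2S)-1-ArBn-1,3-dihydroxypropan-2-yl]-5-methoxybenzoate
Conditions: LiBH4, MeOH (1 equiv), THF, 0 °C
Reagents that add atoms: none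
Why: chemoselective reductive cleavage of the imide as in step 8 (the descriptor of C2 changes from R to S only through the CIP ranking).

Step 14
Reactants: 19 methyl 4-(benzyloxy)-3-[(1S,2S)-1-ArBn-1,3-dihydroxypropan-2-yl]-5-methoxybenzoate
Product: 20 methyl 4-(benzyloxy)-3-[(1S,2S)-1-ArBn-1,3-bis(TBS-oxy)propan-2-yl]-5-methoxybenzoate
Conditions: TBSOTf, 2,6-lutidine, CH2Cl2, −78 to 0 °C
Reagents that add atoms: tert-butyldimethylsilyl triflate CC(C)(C)[Si](C)(C)OS(=O)(=O)C(F)(F)F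
Why: silyl triflate silylation of both hydroxyls as in step 9.

Step 15
Reactants: 20 methyl 4-(benzyloxy)-3-[(1S,2S)-1-ArBn-1,3-bis(TBS-oxy)propan-2-yl]-5-methoxybenzoate
Product: 21 {4-(benzyloxy)-3-[(1S,2S)-1-ArBn-1,3-bis(TBS-oxy)propan-2-yl]-5-methoxyphenyl}methanol
Conditions: i-Bu2AlH, CH2Cl2, −78 to 0 °C; aq. potassium sodium tartrate work-up
Reagents that add atoms: none
Why: hydride reduction of the ester to the benzylic alcohol as in step 10.

Step 16
Reactants: 21 {4-(benzyloxy)-3-[(1S,2S)-1-ArBn-1,3-bis(TBS-oxy)propan-2-yl]-5-methoxyphenyl}methanol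
Product: 22 4-(benzyloxy)-3-[(1S,2S)-1-ArBn-1,3-bis(TBS-oxy)propan-2-yl]-5-methoxybenzyl bromide
Conditions: CBr4, PPh3, CH2Cl2, 0 °C; used at once
Reagents that add atoms: carbon tetrabromide BrC(Br)(Br)Br
Why: Appel bromination as in step 11.

Step 17
Reactants: 23 pent-4-enoyl chloride; 8 (S)-4-benzyloxazolidin-2-one
Product: 24 (S)-4-benzyl-3-(pent-4-enoyl)oxazolidin-2-one
Conditions: n-BuLi, THF, −78 °C; then 23, −78 to 0 °C
Reagents that add atoms: none
Why: N-acylation of the lithiated oxazolidinone with an acid chloride.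

Step 18
Reactants: 24 (S)-4-benzyl-3-(pent-4-enoyl)oxazolidin-2-one (2 equiv); 22 anti-series benzylic bromide
Product: 25 (S)-4-benzyl-3-[(R)-2-{4-(benzyloxy)-3-[(1S,2S)-1-ArBn-1,3-bis(TBS-oxy)propan-2-yl]-5-methoxybenzyl}pent-4-enoyl]oxazolidin-2-one
Conditions: NaN(SiMe3)2, THF, −78 °C; then 22, −78 to −40 °C
Reagents that add atoms: none
Why: Evans asymmetric alkylation, in which the chelated Z sodium enolate is benzylated on the face away from the auxiliary benzyl group and so sets the (R) centre that becomes C4 of the lactone.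

Step 19
Reactants: 25 alkylated imide
Product: 26 (R)-2-{4-(benzyloxy)-3-[(1S,2S)-1-ArBn-1,3-bis(TBS-oxy)propan-2-yl]-5-methoxybenzyl}pent-4-en-1-ol
Conditions: LiBH4, MeOH (1 equiv), THF, 0 °C
Reagents that add atoms: none
Why: reductive cleavage of the imide to the primary alcohol without epimerisation, with the terminal alkene and ethers inert.

Step 20
Reactants: 26 pentenol
Product: 28 (4S)-4-{4-(benzyloxy)-3-[(1S,2S)-1-ArBn-1,3-bis(TBS-oxy)propan-2-yl]-5-methoxybenzyl}tetrahydrofuran-2-ol (anomer mixture), via hydroxy aldehyde 27 (not isolated)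
Conditions: OsO4 (2 mol%), NaIO4, 2,6-lutidine, dioxane/H2O, rt
Reagents that add atoms: sodium periodate [Na+].[O-]I(=O)(=O)=O (terminal oxidant; the new oxygen is delivered through catalytic OsO4 O=[Os](=O)(=O)=O)
Why: Lemieux–Johnson cleavage of the only alkene gives the 4-hydroxy aldehyde, which closes spontaneously to the five-membered lactol (the descriptor changes from R to S only through the CIP ranking).

Step 21
Reactants: 28 lactol
Product: 29 (S)-4-{4-(benzyloxy)-3-[(1S,2S)-1-ArBn-1,3-bis(TBS-oxy)propan-2-yl]-5-methoxybenzyl}dihydrofuran-2(3H)-one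
Conditions: 2,2,6,6-tetramethylpiperidin-1-oxyl (10 mol%), PhI(OAc)2, CH2Cl2, rt
Reagents that add atoms: none
Why: oxoammonium-mediated oxidation of the lactol to the lactone under mild conditions that leave silyl and benzyl ethers intact.

Step 22
Reactants: 29 (S)-lactone; 16 syn-series benzylic bromide
Product: 30 (3S,4S)-3-{4-(benzyloxy)-3-[(1S,2R)-1-ArBn-1,3-bis(TBS-oxy)propan-2-yl]-5-methoxybenzyl}-4-{4-(benzyloxy)-3-[(1S,2S)-1-ArBn-1,3-bis(TBS-oxy)propan-2-yl]-5-methoxybenzyl}dihydrofuran-2(3H)-one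
Conditions: LiN(SiMe3)2, THF, −78 °C; then 16, DMPU, −78 to −40 °C
Reagents that add atoms: none
Why: alkylation of the lactone lithium enolate occurs anti to the C4 benzyl substituent and gives the trans (3S,4S) dibenzylbutyrolactone.

Step 23
Reactants: 30 fully protected lactone
Product: 31 (3S,4S)-3-{4-(benzyloxy)-3-[(1S,2R)-1-ArBn-1,3-dihydroxypropan-2-yl]-5-methoxybenzyl}-4-{4-(benzyloxy)-3-[(1S,2S)-1-ArBn-1,3-dihydroxypropan-2-yl]-5-methoxybenzyl}dihydrofuran-2(3H)-one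
Conditions: Bu4NF, AcOH (1:1), THF, rt to 40 °C
Reagents that add atoms: none
Why: buffered fluoride desilylation frees the four hydroxyls without acid, so the benzylic carbinols cannot ionise and the lactone is not opened.

Step 24
Reactants: 31 tetrabenzyl ether tetraol
Product: 32 (3S,4S)-3-{4-hydroxy-3-[(1S,2R)-1,3-dihydroxy-1-(4-hydroxy-3-methoxyphenyl)propan-2-yl]-5-methoxybenzyl}-4-{4-hydroxy-3-[(1S,2S)-1,3-dihydroxy-1-(4-hydroxy-3-methoxyphenyl)propan-2-yl]-5-methoxybenzyl}dihydrofuran-2(3H)-one (CNP0113972.1)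
Conditions: H2 (1 atm), Pd/C (10%), EtOAc/EtOH, rt, stopped when the fourth benzyl group is gone
Reagents that add atoms: none
Why: neutral catalytic hydrogenolysis cleaves aryl benzyl ethers much faster than secondary benzylic alcohols and avoids the acid that would close the side chains to phenylcoumarans.

**Compound list**

1 | methyl vanillate | COC(=O)c1ccc(O)c(OC)c1 | starting material
2 | allyl bromide | C=CCBr | starting material
3 | methyl 4-(allyloxy)-3-methoxybenzoate | COC(=O)c1ccc(OCC=C)c(OC)c1 | intermediate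
4 | methyl 3-allyl-4-hydroxy-5-methoxybenzoate | COC(=O)c1cc(OC)c(O)c(c1)CC=C | intermediate
5 | methyl 3-allyl-4-(benzyloxy)-5-methoxybenzoate | COC(=O)c1cc(OC)c(OCc2ccccc2)c(c1)CC=C | intermediate
6 | methyl 4-(benzyloxy)-3-methoxy-5-(2-oxoethyl)benzoate | COC(=O)c1cc(OC)c(OCc2ccccc2)c(c1)CC=O | intermediate
7 | 2-[2-(benzyloxy)-3-methoxy-5-(methoxycarbonyl)phenyl]acetic acid | COC(=O)c1cc(OC)c(OCc2ccccc2)c(c1)CC(=O)O | intermediate
8 | (S)-4-benzyloxazolidin-2-one | O=C1N[C@@H](Cc2ccccc2)CO1 | starting material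
9 | mixed pivalic anhydride of 7 (formed in the flask) | COC(=O)c1cc(OC)c(OCc2ccccc2)c(c1)CC(=O)OC(=O)C(C)(C)C | intermediate
10 | methyl 3-{2-[(S)-4-benzyl-2-oxooxazolidin-3-yl]-2-oxoethyl}-4-(benzyloxy)-5-methoxybenzoate | COC(=O)c1cc(OC)c(OCc2ccccc2)c(c1)CC(=O)N1[C@@H](Cc2ccccc2)COC1=O | intermediate
11 | 4-(benzyloxy)-3-methoxybenzaldehyde | O=Cc1ccc(OCc2ccccc2)c(OC)c1 | starting material
12 | (2S,3S) syn aldol adduct | COC(=O)c1cc(OC)c(OCc2ccccc2)c(c1)[C@H](C(=O)N1[C@@H](Cc2ccccc2)COC1=O)[C@H](O)c1ccc(OCc2ccccc2)c(OC)c1 | intermediate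
13 | (1S,2R) diol ester | COC(=O)c1cc(OC)c(OCc2ccccc2)c(c1)[C@H](CO)[C@H](O)c1ccc(OCc2ccccc2)c(OC)c1 | intermediate
14 | (1S,2R) bis-TBS ester | COC(=O)c1cc(OC)c(OCc2ccccc2)c(c1)[C@H](CO[Si](C)(C)C(C)(C)C)[C@H](O[Si](C)(C)C(C)(C)C)c1ccc(OCc2ccccc2)c(OC)c1 | intermediate
15 | (1S,2R) bis-TBS benzylic alcohol | OCc1cc(OC)c(OCc2ccccc2)c(c1)[C@H](CO[Si](C)(C)C(C)(C)C)[C@H](O[Si](C)(C)C(C)(C)C)c1ccc(OCc2ccccc2)c(OC)c1 | intermediate
16 | (1S,2R) bis-TBS benzylic bromide | BrCc1cc(OC)c(OCc2ccccc2)c(c1)[C@H](CO[Si](C)(C)C(C)(C)C)[C@H](O[Si](C)(C)C(C)(C)C)c1ccc(OCc2ccccc2)c(OC)c1 | intermediate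
17 | trimethylsilyl ether of anti adduct 18 (formed in the flask) | COC(=O)c1cc(OC)c(OCc2ccccc2)c(c1)[C@@H](C(=O)N1[C@@H](Cc2ccccc2)COC1=O)[C@H](O[Si](C)(C)C)c1ccc(OCc2ccccc2)c(OC)c1 | intermediate
18 | (2R,3S) anti aldol adduct | COC(=O)c1cc(OC)c(OCc2ccccc2)c(c1)[C@@H](C(=O)N1[C@@H](Cc2ccccc2)COC1=O)[C@H](O)c1ccc(OCc2ccccc2)c(OC)c1 | intermediate
19 | (1S,2S) diol ester | COC(=O)c1cc(OC)c(OCc2ccccc2)c(c1)[C@@H](CO)[C@H](O)c1ccc(OCc2ccccc2)c(OC)c1 | intermediate
20 | (1S,2S) bis-TBS ester | COC(=O)c1cc(OC)c(OCc2ccccc2)c(c1)[C@@H](CO[Si](C)(C)C(C)(C)C)[C@H](O[Si](C)(C)C(C)(C)C)c1ccc(OCc2ccccc2)c(OC)c1 | intermediate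
21 | (1S,2S) bis-TBS benzylic alcohol | OCc1cc(OC)c(OCc2ccccc2)c(c1)[C@@H](CO[Si](C)(C)C(C)(C)C)[C@H](O[Si](C)(C)C(C)(C)C)c1ccc(OCc2ccccc2)c(OC)c1 | intermediate
22 | (1S,2S) bis-TBS benzylic bromide | BrCc1cc(OC)c(OCc2ccccc2)c(c1)[C@@H](CO[Si](C)(C)C(C)(C)C)[C@H](O[Si](C)(C)C(C)(C)C)c1ccc(OCc2ccccc2)c(OC)c1 | intermediate
23 | pent-4-enoyl chloride | C=CCCC(Cl)=O | starting material
24 | (S)-4-benzyl-3-(pent-4-enoyl)oxazolidin-2-one | C=CCCC(=O)N1[C@@H](Cc2ccccc2)COC1=O | intermediate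
25 | (R)-2-benzylated pentenoyl imide | C=CC[C@H](Cc1cc(OC)c(OCc2ccccc2)c(c1)[C@@H](CO[Si](C)(C)C(C)(C)C)[C@H](O[Si](C)(C)C(C)(C)C)c1ccc(OCc2ccccc2)c(OC)c1)C(=O)N1[C@@H](Cc2ccccc2)COC1=O | intermediate
26 | (R)-2-(arylmethyl)pent-4-en-1-ol | C=CC[C@H](Cc1cc(OC)c(OCc2ccccc2)c(c1)[C@@H](CO[Si](C)(C)C(C)(C)C)[C@H](O[Si](C)(C)C(C)(C)C)c1ccc(OCc2ccccc2)c(OC)c1)CO | intermediate
27 | (S)-3-(arylmethyl)-4-hydroxybutanal (formed in the flask) | O=CC[C@H](Cc1cc(OC)c(OCc2ccccc2)c(c1)[C@@H](CO[Si](C)(C)C(C)(C)C)[C@H](O[Si](C)(C)C(C)(C)C)c1ccc(OCc2ccccc2)c(OC)c1)CO | intermediate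
28 | (4S)-4-(arylmethyl)tetrahydrofuran-2-ol (anomer mixture) | OC1C[C@H](Cc2cc(OC)c(OCc3ccccc3)c(c2)[C@@H](CO[Si](C)(C)C(C)(C)C)[C@H](O[Si](C)(C)C(C)(C)C)c2ccc(OCc3ccccc3)c(OC)c2)CO1 | intermediate
29 | (S)-4-(arylmethyl)dihydrofuran-2(3H)-one | O=C1C[C@H](Cc2cc(OC)c(OCc3ccccc3)c(c2)[C@@H](CO[Si](C)(C)C(C)(C)C)[C@H](O[Si](C)(C)C(C)(C)C)c2ccc(OCc3ccccc3)c(OC)c2)CO1 | intermediate
30 | (3S,4S) tetrabenzyl tetra-TBS lactone | COc1cc([C@@H](O[Si](C)(C)C(C)(C)C)[C@H](CO[Si](C)(C)C(C)(C)C)c2cc(C[C@@H]3COC(=O)[C@H]3Cc3cc(OC)c(OCc4ccccc4)c([C@H](CO[Si](C)(C)C(C)(C)C)[C@H](O[Si](C)(C)C(C)(C)C)c4ccc(OCc5ccccc5)c(OC)c4)c3)cc(OC)c2OCc2ccccc2)ccc1OCc1ccccc1 | intermediate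
31 | (3S,4S) tetrabenzyl ether tetraol | COc1cc([C@@H](O)[C@H](CO)c2cc(C[C@@H]3COC(=O)[C@H]3Cc3cc(OC)c(OCc4ccccc4)c([C@H](CO)[C@H](O)c4ccc(OCc5ccccc5)c(OC)c4)c3)cc(OC)c2OCc2ccccc2)ccc1OCc1ccccc1 | intermediate
32 | CNP0113972.1 | COc1cc([C@@H](O)[C@H](CO)c2cc(C[C@@H]3COC(=O)[C@H]3Cc3cc(OC)c(O)c([C@H](CO)[C@H](O)c4ccc(O)c(OC)c4)c3)cc(OC)c2O)ccc1O | target

**Totals**

Total step count: 24. Longest linear sequence: 18 steps (steps 1–6, 12–16, 18–24).

**Three steps most likely to fail**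

Step 12 (anti aldol; the stabilised arylacetyl enolate may give a lower diastereomer ratio or a reversible addition). The fallback sets out from 7 and comes back at 20, replacing the anti aldol by a syn aldol plus inversion of the carbinol centre.
- Acid 7 is coupled through 9 with commercial (R)-4-benzyloxazolidin-2-one (O=C1N[C@H](Cc2ccccc2)CO1) to give the enantiomeric-auxiliary imide F1.
- The boron syn aldol conditions of step 7 with 11 give the (2R,3R) syn adduct F2, which already has the correct C2 configuration.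
- LiBH4 gives the (1R,2S) diol F3, and TBSCl/imidazole in DMF silylates only the primary hydroxyl to give the mono silyl ether F4.
- Dess–Martin periodinane in CH2Cl2 gives the aryl ketone F5, handled without base so that the adjacent centre holds.
- Reduction with BH3·SMe2 and a catalytic amount of the appropriate enantiomer of 1-methyl-3,3-diphenyltetrahydro-1H,3H-pyrrolo[1,2-c][1,3,2]oxazaborole in toluene at −20 °C (Corey–Bakshi–Shibata reduction, aryl as the large group) sets the 1S carbinol and gives the (1S,2S) alcohol F6.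
- TBSOTf/2,6-lutidine converts F6 into 20.

Step 22 (lactone enolate alkylation with a large, labile benzylic bromide; risk of low conversion or double alkylation). The fallback sets out from 15 and comes back at 30, using an aldol addition and deoxygenation instead of an alkylation.
- MnO2 in CH2Cl2 oxidises 15 to the benzaldehyde F7.
- The lithium enolate of 29 (LiN(SiMe3)2, THF, −78 °C) adds to F7 anti to the C4 substituent to give the trans hydroxybenzyl lactone F8 as a mixture of carbinol epimers.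
- 1,1'-Thiocarbonyldiimidazole with catalytic 4-(dimethylamino)pyridine gives the imidazolyl thiocarbonate F9.
- Bu3SnH with azobisisobutyronitrile in toluene at 90 °C (Barton–McCombie deoxygenation) removes the benzylic oxygen without touching C3 and gives 30.

Step 24 (hydrogenolysis in the presence of two free, electron-rich benzylic alcohols; risk of C–O cleavage at those carbinols). The fallback sets out from 30 and comes back at 32, reversing the order of the two deprotections.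
- Hydrogenolysis of 30 (H2, Pd/C, EtOAc) while both carbinols are still silyl ethers gives the tetraphenol tetrasilyl ether F10.
- Bu4NF buffered with AcOH in THF then removes the four silyl groups near neutrality and gives 32.

**Further compounds**

F1 | step 12 | methyl 3-{2-[(R)-4-benzyl-2-oxooxazolidin-3-yl]-2-oxoethyl}-4-(benzyloxy)-5-methoxybenzoate | COC(=O)c1cc(OC)c(OCc2ccccc2)c(c1)CC(=O)N1[C@H](Cc2ccccc2)COC1=O
F2 | step 12 | methyl 3-{(2R,3R)-1-[(R)-4-benzyl-2-oxooxazolidin-3-yl]-3-ArBn-3-hydroxy-1-oxopropan-2-yl}-4-(benzyloxy)-5-methoxybenzoate | COC(=O)c1cc(OC)c(OCc2ccccc2)c(c1)[C@@H](C(=O)N1[C@H](Cc2ccccc2)COC1=O)[C@@H](O)c1ccc(OCc2ccccc2)c(OC)c1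
F3 | step 12 | methyl 4-(benzyloxy)-3-[(1R,2S)-1-ArBn-1,3-dihydroxypropan-2-yl]-5-methoxybenzoate | COC(=O)c1cc(OC)c(OCc2ccccc2)c(c1)[C@@H](CO)[C@@H](O)c1ccc(OCc2ccccc2)c(OC)c1
F4 | step 12 | methyl 4-(benzyloxy)-3-[(1R,2S)-1-ArBn-1-hydroxy-3-(TBS-oxy)propan-2-yl]-5-methoxybenzoate | COC(=O)c1cc(OC)c(OCc2ccccc2)c(c1)[C@@H](CO[Si](C)(C)C(C)(C)C)[C@@H](O)c1ccc(OCc2ccccc2)c(OC)c1
F5 | step 12 | methyl 4-(benzyloxy)-3-[(S)-1-ArBn-1-oxo-3-(TBS-oxy)propan-2-yl]-5-methoxybenzoate | COC(=O)c1cc(OC)c(OCc2ccccc2)c(c1)[C@@H](CO[Si](C)(C)C(C)(C)C)C(=O)c1ccc(OCc2ccccc2)c(OC)c1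
F6 | step 12 | methyl 4-(benzyloxy)-3-[(1S,2S)-1-ArBn-1-hydroxy-3-(TBS-oxy)propan-2-yl]-5-methoxybenzoate | COC(=O)c1cc(OC)c(OCc2ccccc2)c(c1)[C@@H](CO[Si](C)(C)C(C)(C)C)[C@H](O)c1ccc(OCc2ccccc2)c(OC)c1
F7 | step 22 | 4-(benzyloxy)-3-[(1S,2R)-1-ArBn-1,3-bis(TBS-oxy)propan-2-yl]-5-methoxybenzaldehyde | O=Cc1cc(OC)c(OCc2ccccc2)c(c1)[C@H](CO[Si](C)(C)C(C)(C)C)[C@H](O[Si](C)(C)C(C)(C)C)c1ccc(OCc2ccccc2)c(OC)c1
F8 | step 22 | trans lactone 30 carrying a hydroxyl on the C3 benzylic carbon (carbinol epimers) | COc1cc([C@@H](O[Si](C)(C)C(C)(C)C)[C@H](CO[Si](C)(C)C(C)(C)C)c2cc(C[C@@H]3COC(=O)[C@H]3C(O)c3cc(OC)c(OCc4ccccc4)c([C@H](CO[Si](C)(C)C(C)(C)C)[C@H](O[Si](C)(C)C(C)(C)C)c4ccc(OCc5ccccc5)c(OC)c4)c3)cc(OC)c2OCc2ccccc2)ccc1OCc1ccccc1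
F9 | step 22 | O-(imidazol-1-ylthiocarbonyl) derivative of F8 | COc1cc([C@@H](O[Si](C)(C)C(C)(C)C)[C@H](CO[Si](C)(C)C(C)(C)C)c2cc(C[C@@H]3COC(=O)[C@H]3C(OC(=S)n4ccnc4)c3cc(OC)c(OCc4ccccc4)c([C@H](CO[Si](C)(C)C(C)(C)C)[C@H](O[Si](C)(C)C(C)(C)C)c4ccc(OCc5ccccc5)c(OC)c4)c3)cc(OC)c2OCc2ccccc2)ccc1OCc1ccccc1
F10 | step 24 | (3S,4S) tetraphenol tetra-TBS lactone | COc1cc([C@@H](O[Si](C)(C)C(C)(C)C)[C@H](CO[Si](C)(C)C(C)(C)C)c2cc(C[C@@H]3COC(=O)[C@H]3Cc3cc(OC)c(O)c([C@H](CO[Si](C)(C)C(C)(C)C)[C@H](O[Si](C)(C)C(C)(C)C)c4ccc(O)c(OC)c4)c3)cc(OC)c2O)ccc1O
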